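## Structural features

The target (C35H26O8) is made of two trans-2,3-diaryl-2,3-dihydrobenzofurans joined by one C–C bond. The upper unit (ring A: O1, C2, C3, C3a to C7a) carries the formyl group on C5, para to O1, and a 4-hydroxyphenyl group on C2. Its C3 is bonded to C4' of the benzene ring (ring C, C3a' to C7a') of the lower unit, whose dihydrofuran ring (ring B: O1', C2', C3') carries a 4-hydroxyphenyl group on C2' and a 3,5-dihydroxyphenyl group on C3'; C6' bears a hydroxyl group. All four stereocentres are R: C2/C3 are adjacent and trans, C2'/C3' are adjacent and trans, and C3 and C3' face each other across the C4'–C3a' edge of ring C, so the two halves must match in absolute sense. Both C2–O bonds are 4-oxygenated benzylic ethers that ionise in acid (epimerisation, Friedel–Crafts capture by the resorcinol rings), and the five phenols and the aldehyde are sensitive to oxidation, so the phenols travel as methyl ethers to the last step. The real difficulty is ring C, which is 1,2,3,5-tetrasubstituted and holds the two doubly benzylic stereocentres C3 and C3' on neighbouring, crowded positions with no heteroatom handle. The key step uses the fact that O1 is a phenolic oxygen on C7a, made electron-poor by the para formyl group, and C2 is a 4-methoxybenzylic carbon: O1–C2 can be closed by phenol capture of a C2 cation released from a C2 carboxylic acid, which is the hydroxide-opened form of a 3,4-diaryl-3,4-dihydrocoumarin in which C3 is already fixed. In that open-chain acid the aryl group on the benzylic carbon is C4' of ring C; ring B is only the lower dihydrofuran ring and is not bonded to C3.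

## Logic of the disconnections

24 to 23: the five aryl O–CH3 bonds are cut. Free phenols would not survive enolate, palladium or anodic chemistry, so they are carried as methyl ethers. The forward step must cleave five ethers without opening two benzylic C–O bonds or damaging the aldehyde.

23 to 22: O1–C2 is cut and a carboxyl group is added to C2. Ring A opens to a phenol and a 2,3,3-triarylpropanoic acid. One ring and one stereocentre disappear, and the configuration at the carboxyl-bearing carbon no longer matters. The forward step must oxidise the carboxylate selectively beside four electron-rich arenes and close the ring anti to the C3 substituent. Because 22 can lactonise to 21, it is released by hydroxide just before use and electrolysed with only partial neutralisation in an ion-stabilising co-solvent.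

22 to 20 to 19 and 8: the C2–aryl bond is cut (enolate arylation). The C2 aryl group then comes from a commodity halide and needs no stereocontrol. The forward step needs the aldehyde and the phenol masked against strong base, and one acid treatment must later free ester, acetal and phenol together.

19 to 14 and 18: the bond from C3 to the ring A carbon C3a is cut (conjugate addition). This joins the two halves convergently and creates C3 under catalyst control. The forward step must override any bias from the resident C2'/C3' centres and tolerate an ortho-alkoxy boron reagent.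

18 to 17 to 16 to 15: the C–B bond and two protecting groups are removed; the demand is only that the acetal survives metalation and work-up.

14 to 12 and 13: the C4'–vinyl bond is cut (Mizoroki–Heck). A chloride on C4' is the only handle needed and is inert in all earlier steps; the forward step needs a catalyst that activates an electron-rich, ortho-substituted aryl chloride.

12 to 11 to 10 to 9: O1'–C2' is cut and a carboxyl group added to C2', the same one-carbon excision as in ring A but run in its two-stage, well-precedented form. Ring B becomes a six-membered lactone with a single controlled stereocentre. The forward step must oxidise the carboxylate before the phenol and close the ring trans under acid.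

9 to 7 and 8: the C3–aryl bond of the lactone is cut (enolate arylation); either C3 epimer serves.

7 to 5 and 6: the C4–aryl bond is cut (conjugate addition to a planar coumarin). This sets the future C3' and avoids a twisted, doubly ortho-substituted cinnamate; the forward step must tolerate the peri chlorine.

5 to 3 and 4, 3 to 2, 2 to 1: the C3=C4 and lactone C–O bonds, one O–CH3 bond and the C–CHO bond are cut, leading to a symmetric commodity arene. The forward steps need regioselective formylation next to chlorine and cleavage of only the methoxy group ortho to the formyl group.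

## Other disconnections considered

Alternative 1: The cut removes both carbon arms of ring C at once (C4'–C3 and C3a'–C3').
- Forward step: fluoride unmasks 3,5-dimethoxybenzyne from the silyl triflate A1. The enolate of the β-keto ester A2 adds to the aryne carbon remote from the methoxy group, the aryl anion closes onto the ketone, and the four-membered alkoxide fragments to the keto ester A3.
- In favour: one step assembles the tetrasubstituted ring C from two simple pieces with regiochemistry set by the methoxy group. The methoxy group next to the ketone is the one that chelation-controlled demethylation would free for O1'. No halide handle or Mizoroki–Heck step is needed. On assembly of ring C this is the better plan; the chosen route spends steps 1, 3 and 7 on the same two arms.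
- Against: A3 is achiral and sets none of the four stereocentres. C3' arrives as a diaryl ketone that must still gain C2' and become a stereogenic CH. The acetate CH2 (future C3) would have to be arylated with ring A and its ester carbon turned into C2, passing through enolisable α-aryl carbonyl compounds with no evident control of C3 or of the C3/C3' match. A1 itself costs several steps.
- Comparison: both plans rest on one well-understood polar event. In the chosen plan each C–C bond formation also sets a stereocentre under catalyst control, and its step count should be lower once the stereochemical work left after A3 is counted.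

Alternative 2: The cut takes C2' out of ring B as a one-carbon unit (C2'–C3' and O1'–C2').
- Forward step: base eliminates sulfinate from the ring C benzylic sulfone A4 to give the ortho-quinone methide. The ylide formed from the C2-symmetric sulfonium salt A5 adds to the methide carbon (C3'), and the phenoxide displaces the sulfide from C2' to give the bromide A6.
- In favour: the ring and both ring B stereocentres arise in one step, the trans ring follows from anti closure of the betaine, and the bromide of A6 is a better cross-coupling handle than the chloride of 12. On step economy for ring B this alternative is the better one (one step against steps 4 to 6), and A6 could be spliced into the chosen plan in place of 12.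
- Against: absolute control depends on a stoichiometric chiral sulfide and on face selection at a short-lived planar quinone methide of uncertain geometry flanked by bromine; reversible betaine formation can erode selectivity. The chosen route instead fixes C3' by aryl transfer to a coumarin inside a defined chiral pocket. This alternative also says nothing about ring A, C3 or the C3/C3' match.
- Comparison: the annulation is mechanistically as plausible as the anodic contraction; the two are complementary rather than competing.

Alternative 3: The cut dissolves the benzene ring of ring A (C3a–C7a, C4–C5, C6–C7).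
- Forward step: a metal-catalysed [2+2+2] cyclotrimerisation of the ynol-ether diyne A7 with the alkyne acetal A8 builds the arene. Because the tether runs through O1, C2 and C3, the dihydrofuran closes at the same time, giving the silyl acetal A9.
- In favour: three C–C bonds and two rings form in one step, no oxidation is run near the electron-rich arenes, the formyl group arrives masked, and the bulky silyl group steers the acetal to C5. In bond-forming efficiency of the key step it is clearly the better of the two.
- Against: C2 and C3 must be set beforehand on an open chain. C3 is then a propargylic, epimerisable centre, and C2 is a 4-methoxybenzylic alcohol that must be turned into a silyl ynol ether, a function prone to ionisation and to retro-ene loss of ketene. The silyl group must later be removed from C7 by protodesilylation in a molecule with two acid-sensitive benzylic ethers.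
- Comparison: the stereochemical problem is moved, not solved, and the longest linear sequence would be longer. The chosen route is also more convergent, joining ring A to the finished lower half in one catalytic step.

Key step: step 14

Assumption: the (R)-configured ligands of steps 4 and 11 are taken to deliver the aryl group to the α-Re face of the acceptor, as these ligand families do with cyclic enones; if a first run shows the opposite sense, the antipodal ligand is used with no other change.

## Route

Step 1
Reactants: 1 1-chloro-3,5-dimethoxybenzene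
Product: 2 2-chloro-4,6-dimethoxybenzaldehyde
Conditions: POCl3, DMF, 0 to 90 °C; aq. NaOAc
Reagents that add atoms: N,N-dimethylformamide, CN(C)C=O; water, O
Why: Vilsmeier–Haack formylation should occur para to one methoxy group and ortho to the other, next to chlorine, because the site between the two methoxy groups is more hindered. The minor 4-chloro-2,6-dimethoxy isomer would be removed by crystallisation.

Step 2
Reactants: 2 2-chloro-4,6-dimethoxybenzaldehyde
Product: 3 2-chloro-6-hydroxy-4-methoxybenzaldehyde
Conditions: BCl3 (1.2 equiv), CH2Cl2, −78 to 0 °C; H2O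
Reagents that add atoms: none
Why: Chelation-controlled demethylation: BCl3 held between the formyl oxygen and the ortho methoxy oxygen should cleave only that ether, leaving the para methoxy group and the aryl chloride untouched.

Step 3
Reactants: 3 2-chloro-6-hydroxy-4-methoxybenzaldehyde; 4 ethyl (triphenylphosphoranylidene)acetate
Product: 5 5-chloro-7-methoxy-2H-chromen-2-one
Conditions: 4 (1.3 equiv), PhNEt2, 210 °C
Reagents that add atoms: none
Why: Wittig olefination with the stabilised ylide, followed by thermal E-to-Z isomerisation and lactonisation, is a known one-operation coumarin synthesis from salicylaldehydes.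

Step 4
Reactants: 5 5-chloro-7-methoxy-2H-chromen-2-one; 6 (3,5-dimethoxyphenyl)boronic acid
Product: 7 (4R)-5-chloro-4-(3,5-dimethoxyphenyl)-7-methoxy-3,4-dihydro-2H-chromen-2-one
Conditions: Rh(acac)(C2H4)2 (3 mol%), (R)-SEGPHOS (3.3 mol%), 6 (4 equiv), dioxane/H2O (10:1), 60 °C
Reagents that add atoms: none
Why: Hayashi–Miyaura asymmetric 1,4-addition of an arylboronic acid to a coumarin, a known substrate class. The aryl group is delivered perpendicular to the ring plane, so the in-plane C5 chlorine should cost little, and (R)-SEGPHOS should direct the aryl group to the α-Re face, making C4 (the future C3') R.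

Step 5
Reactants: 7 (4R)-5-chloro-4-(3,5-dimethoxyphenyl)-7-methoxy-3,4-dihydro-2H-chromen-2-one; 8 1-bromo-4-methoxybenzene
Product: 9 (4R)-5-chloro-4-(3,5-dimethoxyphenyl)-7-methoxy-3-(4-methoxyphenyl)-3,4-dihydro-2H-chromen-2-one (C3 epimers, trans expected to predominate)
Conditions: LiN(SiMe3)2, THF, −78 °C; ZnCl2, −78 °C to rt; 8, Pd(dba)2 (3 mol%), P(t-Bu)3 (3 mol%), rt to 45 °C
Reagents that add atoms: none
Why: Negishi-type α-arylation of a zinc ester enolate (oxidative addition of 8 to zerovalent palladium, transmetalation, reductive elimination). The zinc enolate should resist ring opening, and the aryl bromide should react well before the hindered, electron-rich C5 chloride; the new C3 centre is not controlled and need not be, since it is erased in step 6.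

Step 6
Reactants: 9 (4R)-5-chloro-4-(3,5-dimethoxyphenyl)-7-methoxy-3-(4-methoxyphenyl)-3,4-dihydro-2H-chromen-2-one
Product: 12 (2R,3R)-4-chloro-3-(3,5-dimethoxyphenyl)-6-methoxy-2-(4-methoxyphenyl)-2,3-dihydro-1-benzofuran, via hydroxy acid 10 (not isolated), via benzylic methyl ether 11 (not isolated)
Conditions: NaOH, THF/H2O, rt; HCl to pH 3, extract; Et3N (0.2 equiv), MeOH, graphite anode, Pt cathode, undivided cell, constant current, ca. 2.5 F/mol, 15 °C; evaporate; TsOH·H2O (0.3 equiv), CH2Cl2, rt
Reagents that add atoms: none
Why: Saponification, non-Kolbe (Hofer–Moest) anodic methoxylation of a 4-methoxyphenylacetic acid and acid-catalysed SN1 etherification are all known. With a weak base only the carboxylic acid is ionised, so its oxidation should release CO2 and a 4-methoxybenzylic cation that methanol traps. TsOH then re-ionises the benzylic ether and the ortho phenol closes the five-membered ring anti to the C3 aryl group, setting C2 as R in the thermodynamically preferred trans ring while C3 from step 4 is untouched.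

Step 7
Reactants: 12 (2R,3R)-4-chloro-3-(3,5-dimethoxyphenyl)-6-methoxy-2-(4-methoxyphenyl)-2,3-dihydro-1-benzofuran; 13 tert-butyl prop-2-enoate
Product: 14 tert-butyl (2E)-3-[(2R,3R)-3-(3,5-dimethoxyphenyl)-6-methoxy-2-(4-methoxyphenyl)-2,3-dihydro-1-benzofuran-4-yl]prop-2-enoate
Conditions: 13 (2 equiv), Pd2(dba)3 (2.5 mol%), [HP(t-Bu)3]BF4 (10 mol%), Cy2NMe, dioxane, 110 °C
Reagents that add atoms: none
Why: Mizoroki–Heck reaction of an electron-rich aryl chloride, made feasible by the bulky, electron-rich P(t-Bu)3 ligand. Syn insertion and syn β-hydride elimination should give the E-acrylate.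

Step 8
Reactants: 15 3-bromo-4-hydroxybenzaldehyde
Product: 16 3-bromo-4-(methoxymethoxy)benzaldehyde
Conditions: MOMCl, i-Pr2NEt, CH2Cl2, 0 °C to rt
Reagents that add atoms: chloromethyl methyl ether, COCCl
Why: O-alkylation of the acidic phenol gives an acetal-type ether that is stable to organolithium, aqueous base and amide base and is later removed by the same acid that frees the ester.

Step 9
Reactants: 16 3-bromo-4-(methoxymethoxy)benzaldehyde
Product: 17 2-bromo-4-(dimethoxymethyl)-1-(methoxymethoxy)benzene
Conditions: HC(OMe)3, MeOH, TsOH·H2O (1 mol%), rt; Et3N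
Reagents that add atoms: trimethyl orthoformate, COC(OC)OC; methanol, CO
Why: Acid-catalysed acetalisation driven by the orthoformate as water scavenger. The brief, anhydrous, weakly acidic conditions should leave the methoxymethyl ether intact.

Step 10
Reactants: 17 2-bromo-4-(dimethoxymethyl)-1-(methoxymethoxy)benzene
Product: 18 2-[5-(dimethoxymethyl)-2-(methoxymethoxy)phenyl]-4,4,5,5-tetramethyl-1,3,2-dioxaborolane
Conditions: n-BuLi, THF, −78 °C; i-PrOBpin, −78 °C to rt; H2O
Reagents that add atoms: 2-isopropoxy-4,4,5,5-tetramethyl-1,3,2-dioxaborolane, CC(C)OB1OC(C)(C)C(C)(C)O1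
Why: Bromine–lithium exchange gives an aryllithium stabilised by the ortho methoxymethoxy group, which is borylated by the isopropoxy boronate. The neutral work-up preserves the acetal.

Step 11
Reactants: 14 tert-butyl (2E)-3-[(2R,3R)-3-(3,5-dimethoxyphenyl)-6-methoxy-2-(4-methoxyphenyl)-2,3-dihydro-1-benzofuran-4-yl]prop-2-enoate; 18 2-[5-(dimethoxymethyl)-2-(methoxymethoxy)phenyl]-4,4,5,5-tetramethyl-1,3,2-dioxaborolane
Product: 19 tert-butyl (3R)-3-[5-(dimethoxymethyl)-2-(methoxymethoxy)phenyl]-3-[(2R,3R)-3-(3,5-dimethoxyphenyl)-6-methoxy-2-(4-methoxyphenyl)-2,3-dihydro-1-benzofuran-4-yl]propanoate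
Conditions: Rh(acac)(C2H4)2 (5 mol%), (R,R)-Ph-bod* (5.5 mol%), 18 (2.5 equiv), KOH (0.2 equiv), dioxane/H2O (10:1), 60 °C
Reagents that add atoms: none
Why: Hayashi–Miyaura 1,4-addition to a β-aryl acrylate, the standard route to 3,3-diarylpropanoates; the chiral diene (1R,4R)-2,5-diphenylbicyclo[2.2.2]octa-2,5-diene gives a highly active monovalent rhodium catalyst. Catalyst control should place the aryl group on the α-Re face and set C3 as R, with the remote C2'/C3' centres exerting only a minor bias. Acetal, methoxymethyl ether and tert-butyl ester tolerate the aqueous base.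

Step 12
Reactants: 19 tert-butyl (3R)-3-[5-(dimethoxymethyl)-2-(methoxymethoxy)phenyl]-3-[(2R,3R)-3-(3,5-dimethoxyphenyl)-6-methoxy-2-(4-methoxyphenyl)-2,3-dihydro-1-benzofuran-4-yl]propanoate; 8 1-bromo-4-methoxybenzene
Product: 20 tert-butyl (3R)-3-[5-(dimethoxymethyl)-2-(methoxymethoxy)phenyl]-3-[(2R,3R)-3-(3,5-dimethoxyphenyl)-6-methoxy-2-(4-methoxyphenyl)-2,3-dihydro-1-benzofuran-4-yl]-2-(4-methoxyphenyl)propanoate (C2 epimers)
Conditions: LiN(SiMe3)2 (2.5 equiv), Pd(dba)2 (5 mol%), P(t-Bu)3 (5 mol%), 8 (1.5 equiv), toluene, rt to 50 °C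
Reagents that add atoms: none
Why: Palladium-catalysed α-arylation of a tert-butyl ester lithium enolate. The bulky ester suppresses Claisen condensation and the crowded product resists a second arylation; the new C2 centre is left uncontrolled because step 14 erases it, and C3 is not acidic.

Step 13
Reactants: 20 tert-butyl (3R)-3-[5-(dimethoxymethyl)-2-(methoxymethoxy)phenyl]-3-[(2R,3R)-3-(3,5-dimethoxyphenyl)-6-methoxy-2-(4-methoxyphenyl)-2,3-dihydro-1-benzofuran-4-yl]-2-(4-methoxyphenyl)propanoate
Product: 22 (3R)-3-[(2R,3R)-3-(3,5-dimethoxyphenyl)-6-methoxy-2-(4-methoxyphenyl)-2,3-dihydro-1-benzofuran-4-yl]-3-(5-formyl-2-hydroxyphenyl)-2-(4-methoxyphenyl)propanoic acid (C2 epimers), via lactone 21 (not isolated)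
Conditions: CF3CO2H/CH2Cl2/H2O (20:75:5), 1,3-dimethoxybenzene, 0 °C to rt; evaporate; NaOH (aq), THF, 0 °C; HCl to pH 4
Reagents that add atoms: water, O; sodium hydroxide, [Na+].[OH-]
Why: One acidolysis removes the tert-butyl ester, the methoxymethyl ether and the dimethyl acetal, with 1,3-dimethoxybenzene intercepting formaldehyde and tert-butyl cations. Material that closes to lactone 21 under the acid is reopened by the short hydroxide treatment, so the open hydroxy acid is what enters the key step.

Step 14
Reactants: 22 (3R)-3-[(2R,3R)-3-(3,5-dimethoxyphenyl)-6-methoxy-2-(4-methoxyphenyl)-2,3-dihydro-1-benzofuran-4-yl]-3-(5-formyl-2-hydroxyphenyl)-2-(4-methoxyphenyl)propanoic acid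
Product: 23 (2R,3R)-3-[(2R,3R)-3-(3,5-dimethoxyphenyl)-6-methoxy-2-(4-methoxyphenyl)-2,3-dihydro-1-benzofuran-4-yl]-2-(4-methoxyphenyl)-2,3-dihydro-1-benzofuran-5-carbaldehyde
Conditions: graphite anode, Pt cathode, undivided cell, 2,4,6-collidine (0.5 equiv), n-Bu4NBF4 (0.1 M), MeCN/(CF3)2CHOH (4:1), constant current, ca. 2.2 F/mol, 20 °C; work-up; TsOH·H2O (5 mol%), CH2Cl2, rt
Reagents that add atoms: none
Why: Proposed new method: the collidine-paired carboxylate is the only anion present and should be oxidised first at graphite, with assistance from the 4-methoxyphenyl ring; loss of CO2 gives the C2 benzylic radical, which is oxidised at the same potential to the 4-methoxybenzylic cation (Hofer–Moest pathway). The phenol oxygen on C7a captures this cation to form O1–C2, and the proton released is reduced to hydrogen at the cathode, so the base is regenerated and half an equivalent suffices. The closest known reaction types are the Hofer–Moest decarboxylative etherification of arylacetic acids by alcohols and the two-stage version used in step 6; the new element is direct intramolecular capture by a free phenol. The ring closes in a 5-exo-trig mode, the oxygen adding to the exocyclic carbon of the quinoid form of the cation. The new stereocentre C2 is controlled by C3: the oxygen approaches the planar cation anti to ring C, and the final trace of acid lets reversible C2–O ionisation funnel material to the trans (2R,3R) ring. The step needs chemoselective oxidation of the carboxylate beside four alkoxyarenes, a phenol and an aldehyde; this is secured by partial neutralisation, by hexafluoroisopropanol, which keeps the phenol protonated and stabilises the cation, by the para formyl group, which makes the phenol hard to oxidise, and by a low current density. Five-membered oxygen capture should outrun the competing fates of the cation (seven-membered Friedel–Crafts closure onto the 3,5-dimethoxyphenyl ring, 1,2-aryl shift, loss of the C3 proton), and C3 itself takes no part, so only the carboxyl-bearing carbon loses its configuration.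

Step 15
Reactants: 23 (2R,3R)-3-[(2R,3R)-3-(3,5-dimethoxyphenyl)-6-methoxy-2-(4-methoxyphenyl)-2,3-dihydro-1-benzofuran-4-yl]-2-(4-methoxyphenyl)-2,3-dihydro-1-benzofuran-5-carbaldehyde
Product: 24 (2R,3R)-3-[(2R,3R)-3-(3,5-dihydroxyphenyl)-6-hydroxy-2-(4-hydroxyphenyl)-2,3-dihydro-1-benzofuran-4-yl]-2-(4-hydroxyphenyl)-2,3-dihydro-1-benzofuran-5-carbaldehyde
Conditions: BBr3 (12 equiv), CH2Cl2, −78 to 0 °C; H2O/MeOH, 0 °C
Reagents that add atoms: none
Why: Lewis-acid cleavage of aryl methyl ethers (bromide attacks the methyl group of the boron-complexed ether). Complexation of the ether oxygens should also make the 4-oxygenated aryl groups poorer donors and so disfavour ionisation of the two benzylic C–O bonds, and any bromo-boronate adduct of the aldehyde reverts on aqueous work-up; no stereocentre is touched.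

## Compound list

1 | 1-chloro-3,5-dimethoxybenzene | COc1cc(Cl)cc(OC)c1 | starting material
2 | 2-chloro-4,6-dimethoxybenzaldehyde | O=Cc1c(Cl)cc(OC)cc1OC | intermediate
3 | 2-chloro-6-hydroxy-4-methoxybenzaldehyde | O=Cc1c(Cl)cc(OC)cc1O | intermediate
4 | ethyl (triphenylphosphoranylidene)acetate | CCOC(=O)C=P(c1ccccc1)(c1ccccc1)c1ccccc1 | starting material
5 | 5-chloro-7-methoxy-2H-chromen-2-one | O=C1C=Cc2c(Cl)cc(OC)cc2O1 | intermediate
6 | (3,5-dimethoxyphenyl)boronic acid | OB(O)c1cc(OC)cc(OC)c1 | starting material
7 | (4R)-5-chloro-4-(3,5-dimethoxyphenyl)-7-methoxy-3,4-dihydro-2H-chromen-2-one | O=C1C[C@H](c2cc(OC)cc(OC)c2)c2c(Cl)cc(OC)cc2O1 | intermediate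
8 | 1-bromo-4-methoxybenzene (4-bromoanisole) | COc1ccc(Br)cc1 | starting material
9 | (4R)-5-chloro-4-(3,5-dimethoxyphenyl)-7-methoxy-3-(4-methoxyphenyl)-3,4-dihydro-2H-chromen-2-one (C3 epimers) | O=C1C(c2ccc(OC)cc2)[C@H](c2cc(OC)cc(OC)c2)c2c(Cl)cc(OC)cc2O1 | intermediate
10 | (3R)-3-(2-chloro-6-hydroxy-4-methoxyphenyl)-3-(3,5-dimethoxyphenyl)-2-(4-methoxyphenyl)propanoic acid (C2 epimers) | OC(=O)C(c1ccc(OC)cc1)[C@H](c1cc(OC)cc(OC)c1)c1c(Cl)cc(OC)cc1O | intermediate
11 | 3-chloro-2-[(1R)-1-(3,5-dimethoxyphenyl)-2-methoxy-2-(4-methoxyphenyl)ethyl]-5-methoxyphenol (epimers at the methoxy-bearing carbon) | COC(c1ccc(OC)cc1)[C@H](c1cc(OC)cc(OC)c1)c1c(Cl)cc(OC)cc1O | intermediate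
12 | (2R,3R)-4-chloro-3-(3,5-dimethoxyphenyl)-6-methoxy-2-(4-methoxyphenyl)-2,3-dihydro-1-benzofuran | Clc1cc(OC)cc2c1[C@@H](c1cc(OC)cc(OC)c1)[C@H](c1ccc(OC)cc1)O2 | intermediate
13 | tert-butyl prop-2-enoate (tert-butyl acrylate) | C=CC(=O)OC(C)(C)C | starting material
14 | tert-butyl (2E)-3-[(2R,3R)-3-(3,5-dimethoxyphenyl)-6-methoxy-2-(4-methoxyphenyl)-2,3-dihydro-1-benzofuran-4-yl]prop-2-enoate | CC(C)(C)OC(=O)/C=C/c1cc(OC)cc2c1[C@@H](c1cc(OC)cc(OC)c1)[C@H](c1ccc(OC)cc1)O2 | intermediate
15 | 3-bromo-4-hydroxybenzaldehyde | O=Cc1ccc(O)c(Br)c1 | starting material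
16 | 3-bromo-4-(methoxymethoxy)benzaldehyde | O=Cc1ccc(OCOC)c(Br)c1 | intermediate
17 | 2-bromo-4-(dimethoxymethyl)-1-(methoxymethoxy)benzene | COC(OC)c1ccc(OCOC)c(Br)c1 | intermediate
18 | 2-[5-(dimethoxymethyl)-2-(methoxymethoxy)phenyl]-4,4,5,5-tetramethyl-1,3,2-dioxaborolane | COC(OC)c1ccc(OCOC)c(c1)B1OC(C)(C)C(C)(C)O1 | intermediate
19 | tert-butyl (3R)-3-[5-(dimethoxymethyl)-2-(methoxymethoxy)phenyl]-3-[(2R,3R)-3-(3,5-dimethoxyphenyl)-6-methoxy-2-(4-methoxyphenyl)-2,3-dihydro-1-benzofuran-4-yl]propanoate | CC(C)(C)OC(=O)C[C@@H](c1cc(C(OC)OC)ccc1OCOC)c1cc(OC)cc2c1[C@@H](c1cc(OC)cc(OC)c1)[C@H](c1ccc(OC)cc1)O2 | intermediate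
20 | tert-butyl (3R)-3-[5-(dimethoxymethyl)-2-(methoxymethoxy)phenyl]-3-[(2R,3R)-3-(3,5-dimethoxyphenyl)-6-methoxy-2-(4-methoxyphenyl)-2,3-dihydro-1-benzofuran-4-yl]-2-(4-methoxyphenyl)propanoate (C2 epimers) | CC(C)(C)OC(=O)C(c1ccc(OC)cc1)[C@@H](c1cc(C(OC)OC)ccc1OCOC)c1cc(OC)cc2c1[C@@H](c1cc(OC)cc(OC)c1)[C@H](c1ccc(OC)cc1)O2 | intermediate
21 | (4R)-4-[(2R,3R)-3-(3,5-dimethoxyphenyl)-6-methoxy-2-(4-methoxyphenyl)-2,3-dihydro-1-benzofuran-4-yl]-3-(4-methoxyphenyl)-2-oxo-3,4-dihydro-2H-chromene-6-carbaldehyde (C3 epimers) | O=Cc1ccc2OC(=O)C(c3ccc(OC)cc3)[C@H](c3cc(OC)cc4c3[C@@H](c3cc(OC)cc(OC)c3)[C@H](c3ccc(OC)cc3)O4)c2c1 | intermediate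
22 | (3R)-3-[(2R,3R)-3-(3,5-dimethoxyphenyl)-6-methoxy-2-(4-methoxyphenyl)-2,3-dihydro-1-benzofuran-4-yl]-3-(5-formyl-2-hydroxyphenyl)-2-(4-methoxyphenyl)propanoic acid (C2 epimers) | O=Cc1ccc(O)c(c1)[C@@H](c1cc(OC)cc2c1[C@@H](c1cc(OC)cc(OC)c1)[C@H](c1ccc(OC)cc1)O2)C(c1ccc(OC)cc1)C(=O)O | intermediate
23 | (2R,3R)-3-[(2R,3R)-3-(3,5-dimethoxyphenyl)-6-methoxy-2-(4-methoxyphenyl)-2,3-dihydro-1-benzofuran-4-yl]-2-(4-methoxyphenyl)-2,3-dihydro-1-benzofuran-5-carbaldehyde | O=Cc1ccc2c(c1)[C@@H](c1cc(OC)cc3c1[C@@H](c1cc(OC)cc(OC)c1)[C@H](c1ccc(OC)cc1)O3)[C@H](c1ccc(OC)cc1)O2 | intermediate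
24 | (2R,3R)-3-[(2R,3R)-3-(3,5-dihydroxyphenyl)-6-hydroxy-2-(4-hydroxyphenyl)-2,3-dihydro-1-benzofuran-4-yl]-2-(4-hydroxyphenyl)-2,3-dihydro-1-benzofuran-5-carbaldehyde | O=Cc1ccc2c(c1)[C@@H](c1cc(O)cc3c1[C@@H](c1cc(O)cc(O)c1)[C@H](c1ccc(O)cc1)O3)[C@H](c1ccc(O)cc1)O2 | target

## Step count and least certain steps

Total: 15 steps. Longest linear sequence: 12 steps (steps 1 to 7, then 11 to 15); steps 8 to 10 form the three-step side branch to 18.

Step 14 (key step). The most likely failure is loss of chemoselectivity at the anode: electron transfer from one of the dialkoxyarene rings or from collidine-bound phenol would lead to arene coupling and over-oxidation. The second is diversion of the cation before oxygen capture, by loss of the C3 proton (which would erase C3), by a 1,2-aryl shift, or by seven-membered Friedel–Crafts closure. The same anodic selectivity is tested first, on simpler material, in step 6. The fallback uses known chemistry, sets out from 22 and returns at 23. 22 is electrolysed under classical non-Kolbe conditions (Et3N 0.2 equiv, MeOH, graphite anode), where the solvent captures the cation at once and gives 4-hydroxy-3-[(1R)-1-[(2R,3R)-3-(3,5-dimethoxyphenyl)-6-methoxy-2-(4-methoxyphenyl)-2,3-dihydro-1-benzofuran-4-yl]-2-methoxy-2-(4-methoxyphenyl)ethyl]benzaldehyde F1. A catalytic amount of TsOH·H2O in CH2Cl2 then ionises the benzylic ether and the phenol closes the trans ring, as in the acid-mediated cyclisations of triarylethanol derivatives.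

Step 11. Poor facial selectivity is the main concern, because the crowded ortho substituent of the acrylate and its two resident stereocentres may oppose the catalyst. Slow transmetalation of the ortho-alkoxy boronate with competing protodeboronation is the second. The fallback sets out from 14 and 17 and returns at 19. A Mizoroki–Heck arylation of 14 with 17 (Pd2(dba)3, [HP(t-Bu)3]BF4, Cy2NMe) should give the stereodefined tert-butyl (2E)-3-[5-(dimethoxymethyl)-2-(methoxymethoxy)phenyl]-3-[(2R,3R)-3-(3,5-dimethoxyphenyl)-6-methoxy-2-(4-methoxyphenyl)-2,3-dihydro-1-benzofuran-4-yl]prop-2-enoate F2. Its C3 centre is then set by copper hydride conjugate reduction (Cu(OAc)2, the matching enantiomer of DTBM-SEGPHOS, diethoxymethylsilane, t-BuOH, toluene), so that a hydride rather than an aryl group is delivered under catalyst control.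

Step 5. The lactone enolate may open to a ketene and phenoxide and oligomerise, or the catalyst may insert into the C5–Cl bond. The fallback sets out from 7 and returns at 10. 7 is opened with KOt-Bu in t-BuOH/THF and the phenoxide capped in the same flask with MOMCl to give tert-butyl (3R)-3-[2-chloro-4-methoxy-6-(methoxymethoxy)phenyl]-3-(3,5-dimethoxyphenyl)propanoate F3. Standard tert-butyl ester α-arylation (LiN(SiMe3)2, Pd(dba)2, P(t-Bu)3, 8) gives tert-butyl (3R)-3-[2-chloro-4-methoxy-6-(methoxymethoxy)phenyl]-3-(3,5-dimethoxyphenyl)-2-(4-methoxyphenyl)propanoate F4. Aqueous CF3CO2H then releases 10, which enters the electrolysis of step 6.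

Step 4. Insertion into the poorly electrophilic coumarin may be too slow beside the peri chlorine, so that protodeboronation of 6 consumes the reagent. The fallback sets out from 5 and returns at 7. An oxidative Heck arylation of 5 with 6 (Pd(OAc)2, 1,10-phenanthroline, O2, DMF) gives 5-chloro-4-(3,5-dimethoxyphenyl)-7-methoxy-2H-chromen-2-one F5. The stereocentre is then set by asymmetric copper hydride 1,4-reduction of this 4-arylcoumarin (Cu(OAc)2, the matching enantiomer of DTBM-SEGPHOS, diethoxymethylsilane, t-BuOH), a known reaction of this substrate class.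

Step 15. Lewis-acid ionisation of the two benzylic C–O bonds may occur once the resorcinol rings are free, leading to Friedel–Crafts closure or epimerisation, and the aldehyde may be converted to bromo-boronate species that do not revert cleanly. The fallback addresses the aldehyde, sets out from 23 and returns at 24. The aldehyde is masked with ethane-1,2-dithiol and BF3·OEt2 as (2R,3R)-4-[(2R,3R)-5-(1,3-dithiolan-2-yl)-2-(4-methoxyphenyl)-2,3-dihydro-1-benzofuran-3-yl]-3-(3,5-dimethoxyphenyl)-6-methoxy-2-(4-methoxyphenyl)-2,3-dihydro-1-benzofuran F6. BBr3 then gives 5-[(2R,3R)-4-[(2R,3R)-5-(1,3-dithiolan-2-yl)-2-(4-hydroxyphenyl)-2,3-dihydro-1-benzofuran-3-yl]-6-hydroxy-2-(4-hydroxyphenyl)-2,3-dihydro-1-benzofuran-3-yl]benzene-1,3-diol F7, and the aldehyde is released by thioacetal exchange with glyoxylic acid in acetic acid.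

## Further compounds

F1 | step 14 | 4-hydroxy-3-[(1R)-1-[(2R,3R)-3-(3,5-dimethoxyphenyl)-6-methoxy-2-(4-methoxyphenyl)-2,3-dihydro-1-benzofuran-4-yl]-2-methoxy-2-(4-methoxyphenyl)ethyl]benzaldehyde | O=Cc1ccc(O)c(c1)[C@@H](c1cc(OC)cc2c1[C@@H](c1cc(OC)cc(OC)c1)[C@H](c1ccc(OC)cc1)O2)C(OC)c1ccc(OC)cc1
F2 | step 11 | tert-butyl (2E)-3-[5-(dimethoxymethyl)-2-(methoxymethoxy)phenyl]-3-[(2R,3R)-3-(3,5-dimethoxyphenyl)-6-methoxy-2-(4-methoxyphenyl)-2,3-dihydro-1-benzofuran-4-yl]prop-2-enoate | CC(C)(C)OC(=O)/C=C(/c1cc(C(OC)OC)ccc1OCOC)c1cc(OC)cc2c1[C@@H](c1cc(OC)cc(OC)c1)[C@H](c1ccc(OC)cc1)O2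
F3 | step 5 | tert-butyl (3R)-3-[2-chloro-4-methoxy-6-(methoxymethoxy)phenyl]-3-(3,5-dimethoxyphenyl)propanoate | CC(C)(C)OC(=O)C[C@H](c1cc(OC)cc(OC)c1)c1c(Cl)cc(OC)cc1OCOC
F4 | step 5 | tert-butyl (3R)-3-[2-chloro-4-methoxy-6-(methoxymethoxy)phenyl]-3-(3,5-dimethoxyphenyl)-2-(4-methoxyphenyl)propanoate (C2 epimers) | CC(C)(C)OC(=O)C(c1ccc(OC)cc1)[C@H](c1cc(OC)cc(OC)c1)c1c(Cl)cc(OC)cc1OCOC
F5 | step 4 | 5-chloro-4-(3,5-dimethoxyphenyl)-7-methoxy-2H-chromen-2-one | O=C1C=C(c2cc(OC)cc(OC)c2)c2c(Cl)cc(OC)cc2O1
F6 | step 15 | (2R,3R)-4-[(2R,3R)-5-(1,3-dithiolan-2-yl)-2-(4-methoxyphenyl)-2,3-dihydro-1-benzofuran-3-yl]-3-(3,5-dimethoxyphenyl)-6-methoxy-2-(4-methoxyphenyl)-2,3-dihydro-1-benzofuran | S1CCSC1c1ccc2c(c1)[C@@H](c1cc(OC)cc3c1[C@@H](c1cc(OC)cc(OC)c1)[C@H](c1ccc(OC)cc1)O3)[C@H](c1ccc(OC)cc1)O2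
F7 | step 15 | 5-[(2R,3R)-4-[(2R,3R)-5-(1,3-dithiolan-2-yl)-2-(4-hydroxyphenyl)-2,3-dihydro-1-benzofuran-3-yl]-6-hydroxy-2-(4-hydroxyphenyl)-2,3-dihydro-1-benzofuran-3-yl]benzene-1,3-diol | S1CCSC1c1ccc2c(c1)[C@@H](c1cc(O)cc3c1[C@@H](c1cc(O)cc(O)c1)[C@H](c1ccc(O)cc1)O3)[C@H](c1ccc(O)cc1)O2
A1 | alternative 1 | 3,5-dimethoxy-2-(trimethylsilyl)phenyl trifluoromethanesulfonate | COc1cc(OC)c([Si](C)(C)C)c(OS(=O)(=O)C(F)(F)F)c1
A2 | alternative 1 | ethyl 3-(3,5-dimethoxyphenyl)-3-oxopropanoate | CCOC(=O)CC(=O)c1cc(OC)cc(OC)c1
A3 | alternative 1 | ethyl 2-[2-(3,5-dimethoxybenzoyl)-3,5-dimethoxyphenyl]acetate | CCOC(=O)Cc1cc(OC)cc(OC)c1C(=O)c1cc(OC)cc(OC)c1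
A4 | alternative 2 | 3-bromo-2-[(3,5-dimethoxyphenyl)(4-methylbenzenesulfonyl)methyl]-5-methoxyphenol | Cc1ccc(cc1)S(=O)(=O)C(c1cc(OC)cc(OC)c1)c1c(O)cc(OC)cc1Br
A5 | alternative 2 | (2R,5R)-1-[(4-methoxyphenyl)methyl]-2,5-dimethylthiolan-1-ium tetrafluoroborate | C[C@@H]1CC[C@@H](C)[S+]1Cc1ccc(OC)cc1.F[B-](F)(F)F
A6 | alternative 2 | (2R,3R)-4-bromo-3-(3,5-dimethoxyphenyl)-6-methoxy-2-(4-methoxyphenyl)-2,3-dihydro-1-benzofuran | Brc1cc(OC)cc2c1[C@@H](c1cc(OC)cc(OC)c1)[C@H](c1ccc(OC)cc1)O2
A7 | alternative 3 | ({[(1R,2S)-2-[(2R,3R)-3-(3,5-dimethoxyphenyl)-6-methoxy-2-(4-methoxyphenyl)-2,3-dihydro-1-benzofuran-4-yl]-1-(4-methoxyphenyl)but-3-yn-1-yl]oxy}ethynyl)tri(propan-2-yl)silane | CC(C)[Si](C(C)C)(C(C)C)C#CO[C@@H](c1ccc(OC)cc1)[C@@H](C#C)c1cc(OC)cc2c1[C@@H](c1cc(OC)cc(OC)c1)[C@H](c1ccc(OC)cc1)O2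
A8 | alternative 3 | 3,3-diethoxyprop-1-yne | C#CC(OCC)OCC
A9 | alternative 3 | [(2R,3R)-5-(diethoxymethyl)-3-[(2R,3R)-3-(3,5-dimethoxyphenyl)-6-methoxy-2-(4-methoxyphenyl)-2,3-dihydro-1-benzofuran-4-yl]-2-(4-methoxyphenyl)-2,3-dihydro-1-benzofuran-7-yl]tri(propan-2-yl)silane | CCOC(OCC)c1cc([Si](C(C)C)(C(C)C)C(C)C)c2c(c1)[C@@H](c1cc(OC)cc3c1[C@@H](c1cc(OC)cc(OC)c1)[C@H](c1ccc(OC)cc1)O3)[C@H](c1ccc(OC)cc1)O2
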